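**Plan**

- Retrosynthesis: the three benzyl ethers and the acetonide come off last; the C5–O and C7–O bonds go back to C–F; ring C is opened at O1–C8a; the diketone is cut at C3–C4, the methyl ketone at C1'–C2, and the side chain at C7''–C8'' and at the ether O–C8''.
- Enabling feature: C8a, C5 and C7 of ring A all carry oxygen and lie ortho, ortho and para to C4a, the carbon that bears the C4 carbonyl, so all three C–O bonds can come from the C–F bonds of one symmetric 2,4,6-trifluorobenzoyl group by SNAr.
- Forward order: ring B is etherified and its side chain built first (glycolate imide, aldol, reduction, acetonide); C1' is then acetylated, the enolate is acylated with the trifluorobenzoyl unit, ring C closes by fluoride displacement, and ring A receives its two oxygens afterwards. Ring C is the only ring of the target that is formed; rings A and B are bought.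
- Stereochemistry: C7'' and C8'' are set together in one Evans syn-aldol reaction under control of (R)-4-benzyl-2-oxazolidinone. The syn adduct corresponds to the threo (7''S,8''S) diol, and no later step breaks a bond at either centre.

Key step: step 9

Assumption: in the double fluoride exchange the fluoride para to the C4 carbonyl (C7) is taken to react before the ortho one (C5); the order has no bearing on the product.

**Route**

Step 1
Reactants: 1 4-bromo-2,6-dimethoxyphenol; 2 ethyl bromoacetate
Product: 3 ethyl 2-(4-bromo-2,6-dimethoxyphenoxy)acetate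
Conditions: K2CO3, acetone, reflux
Reagents that add atoms: none
Why: Williamson ether synthesis, in which the potassium phenoxide displaces bromide from the activated primary α-bromo ester by SN2 and the two flanking methoxy groups do not hinder attack on so unhindered an electrophile.

Step 2
Reactants: 3 ethyl 2-(4-bromo-2,6-dimethoxyphenoxy)acetate
Product: 4 2-(4-bromo-2,6-dimethoxyphenoxy)acetic acid
Conditions: LiOH, THF/H2O, rt; then 1 M HCl to pH 2
Reagents that add atoms: lithium hydroxide, [Li+].[OH-]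
Why: Saponification of the ethyl ester by hydroxide through acyl–oxygen cleavage, under which the aryl bromide and the aryl ethers are inert.

Step 3
Reactants: 4 2-(4-bromo-2,6-dimethoxyphenoxy)acetic acid; 5 (R)-4-benzyl-2-oxazolidinone
Product: 7 (R)-4-benzyl-3-[2-(4-bromo-2,6-dimethoxyphenoxy)acetyl]oxazolidin-2-one, via mixed pivalic anhydride 6 (not isolated)
Conditions: t-BuCOCl, Et3N, THF, −20 °C; then 5, LiCl, −20 °C → rt
Reagents that add atoms: none
Why: N-Acylation of the oxazolidinone through a mixed anhydride, in which the LiCl-activated oxazolidinone attacks the unhindered aryloxyacetyl carbonyl of 6 and not the tert-butyl-shielded pivaloyl carbonyl.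

Step 4
Reactants: 7 (R)-4-benzyl-3-[2-(4-bromo-2,6-dimethoxyphenoxy)acetyl]oxazolidin-2-one; 8 4-benzyloxybenzaldehyde
Product: 10 (R)-4-benzyl-3-[(2R,3S)-3-(4-benzyloxyphenyl)-2-(4-bromo-2,6-dimethoxyphenoxy)-3-hydroxypropanoyl]oxazolidin-2-one, via Z-dibutylboron enolate 9 (not isolated)
Conditions: n-Bu2BOTf, i-Pr2NEt, CH2Cl2, −78 → 0 °C; then 8, −78 → 0 °C; then pH 7 buffer, MeOH, 30% H2O2, 0 °C
Reagents that add atoms: none
Why: Evans boron syn-aldol reaction, in which soft enolisation gives the Z-enolate 9 that adds to the aldehyde through a closed Zimmerman–Traxler chair with opposed imide dipoles while the benzyl group of the (R)-auxiliary blocks one enolate face, so that C8'' and C7'' are set together as the syn adduct, (2R,3S) in the imide and (7''S,8''S) in the numbering of the target once C9'' is reduced.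

Step 5
Reactants: 10 (R)-4-benzyl-3-[(2R,3S)-3-(4-benzyloxyphenyl)-2-(4-bromo-2,6-dimethoxyphenoxy)-3-hydroxypropanoyl]oxazolidin-2-one
Product: 11 (1S,2S)-1-(4-benzyloxyphenyl)-2-(4-bromo-2,6-dimethoxyphenoxy)propane-1,3-diol
Conditions: LiBH4, MeOH (1.1 equiv), THF, 0 °C
Reagents that add atoms: none
Why: Reductive cleavage of the N-acyl oxazolidinone, in which LiBH4 delivers hydride to the exocyclic imide carbonyl, the auxiliary is expelled and the aldehyde so formed is reduced on to the primary alcohol, while nothing present is basic enough to enolise C8'' before it loses its carbonyl neighbour.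

Step 6
Reactants: 11 (1S,2S)-1-(4-benzyloxyphenyl)-2-(4-bromo-2,6-dimethoxyphenoxy)propane-1,3-diol
Product: 12 (4S,5S)-4-(4-benzyloxyphenyl)-5-(4-bromo-2,6-dimethoxyphenoxy)-2,2-dimethyl-1,3-dioxane
Conditions: Me2C(OMe)2, catalytic PPTS, CH2Cl2, rt
Reagents that add atoms: 2,2-dimethoxypropane, COC(C)(C)OC
Why: Acid-catalysed transketalisation closes the six-membered 1,3-dioxane across O7'' and O9'' without breaking a C–O bond at either stereocentre, and the small vicinal coupling expected for the cis-4,5-disubstituted dioxane offers a check of the threo configuration.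

Step 7
Reactants: 12 (4S,5S)-4-(4-benzyloxyphenyl)-5-(4-bromo-2,6-dimethoxyphenoxy)-2,2-dimethyl-1,3-dioxane; 13 N-methoxy-N-methylacetamide
Product: 15 1-[4-{[(4S,5S)-4-(4-benzyloxyphenyl)-2,2-dimethyl-1,3-dioxan-5-yl]oxy}-3,5-dimethoxyphenyl]ethanone, via aryllithium 14 (not isolated)
Conditions: n-BuLi, THF, −78 °C; then 13, −78 → 0 °C; then AcOH
Reagents that add atoms: none
Why: Bromine–lithium exchange is faster at −78 °C than any deprotonation of the benzyl ether or the dioxane, and the aryllithium adds only once to the Weinreb amide because the chelated adduct does not collapse before the acidic quench (Weinreb ketone synthesis).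

Step 8
Reactants: 15 1-[4-{[(4S,5S)-4-(4-benzyloxyphenyl)-2,2-dimethyl-1,3-dioxan-5-yl]oxy}-3,5-dimethoxyphenyl]ethanone; 16 2,4,6-trifluorobenzoyl chloride
Product: 18 1-[4-{[(4S,5S)-4-(4-benzyloxyphenyl)-2,2-dimethyl-1,3-dioxan-5-yl]oxy}-3,5-dimethoxyphenyl]-3-(2,4,6-trifluorophenyl)propane-1,3-dione, via lithium enolate 17 (not isolated)
Conditions: LiN(SiMe3)2 (2.1 equiv), THF, −78 °C; then 16, −78 → −20 °C; then AcOH
Reagents that add atoms: none
Why: Claisen-type C-acylation of a preformed lithium enolate by an acid chloride, in which the second equivalent of amide base removes the acidic proton of the diketone as it forms and so prevents double acylation, while at low temperature neither base nor enolate should attack the fluorinated ring.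

Step 9
Reactants: 18 1-[4-{[(4S,5S)-4-(4-benzyloxyphenyl)-2,2-dimethyl-1,3-dioxan-5-yl]oxy}-3,5-dimethoxyphenyl]-3-(2,4,6-trifluorophenyl)propane-1,3-dione
Product: 20 2-[4-{[(4S,5S)-4-(4-benzyloxyphenyl)-2,2-dimethyl-1,3-dioxan-5-yl]oxy}-3,5-dimethoxyphenyl]-5,7-difluoro-4H-chromen-4-one, via potassium Z-enolate 19 (not isolated)
Conditions: K2CO3, DMF, rt → 50 °C
Reagents that add atoms: none
Why: K2CO3 deprotonates the diketone to the Z-enolate 19, whose oxygen on the ring B side adds to an ortho C–F carbon of the trifluorophenyl ring while the charge is taken up by the C4 carbonyl and the two other fluorines, and fluoride is then expelled (intramolecular SNAr by addition–elimination). The closest known reaction type is the base-mediated cyclisation of 1-(2-fluoroaryl)-1,3-diketones to chromones and flavones. Ring C closes as a six-membered O-cyclisation that forms O1–C8a, a 6-endo-trig closure when counted against the C4a=C8a bond that accepts the charge. No stereocentre is formed, and C7'' and C8'' are remote, non-acidic centres that carbonate cannot touch. The step needs O- over C-attack and intra- over intermolecular substitution: C3 or the C4 oxygen could only close a four-membered ring, and the six-membered transition state should outrun attack on a second molecule. The two ortho fluorides are related by symmetry, so a single flavone should form, with the C5 and C7 fluorides left in place for step 10.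

Step 10
Reactants: 20 2-[4-{[(4S,5S)-4-(4-benzyloxyphenyl)-2,2-dimethyl-1,3-dioxan-5-yl]oxy}-3,5-dimethoxyphenyl]-5,7-difluoro-4H-chromen-4-one
Product: 22 5,7-bis(benzyloxy)-2-[4-{[(4S,5S)-4-(4-benzyloxyphenyl)-2,2-dimethyl-1,3-dioxan-5-yl]oxy}-3,5-dimethoxyphenyl]-4H-chromen-4-one, via 7-benzyloxy-5-fluoroflavone 21 (not isolated)
Conditions: BnOH (4 equiv), NaH (3 equiv), THF, 0 °C; then 20, DMSO co-solvent, rt → 60 °C
Reagents that add atoms: benzyl alcohol, OCc1ccccc1
Why: Intermolecular SNAr by addition–elimination, in which the fluorides at C7 and C5, para and ortho to the C4 carbonyl, are displaced in turn by sodium benzyloxide, while addition of the alkoxide at C2 is reversible in the absence of water and should not end in ring opening.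

Step 11
Reactants: 22 5,7-bis(benzyloxy)-2-[4-{[(4S,5S)-4-(4-benzyloxyphenyl)-2,2-dimethyl-1,3-dioxan-5-yl]oxy}-3,5-dimethoxyphenyl]-4H-chromen-4-one
Product: 23 5,7-bis(benzyloxy)-2-[4-{[(1S,2S)-1-(4-benzyloxyphenyl)-1,3-dihydroxypropan-2-yl]oxy}-3,5-dimethoxyphenyl]-4H-chromen-4-one
Conditions: AcOH/H2O 4:1, 40 °C
Reagents that add atoms: none
Why: Acid-catalysed acetal hydrolysis proceeds by ionisation at the ketal carbon and not at C7'', so in dilute acetic acid the benzylic configuration should be retained while the benzyl ethers and the flavone are inert.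

Step 12
Reactants: 23 5,7-bis(benzyloxy)-2-[4-{[(1S,2S)-1-(4-benzyloxyphenyl)-1,3-dihydroxypropan-2-yl]oxy}-3,5-dimethoxyphenyl]-4H-chromen-4-one
Product: 24 (7''S,8''S)-4'',5,7-trihydroxy-3',5'-dimethoxy-4',8''-oxyflavonolignan-7'',9''-diol
Conditions: H2 (1 atm), palladium on carbon (Pd/C), EtOAc/MeOH, rt
Reagents that add atoms: none
Why: Catalytic hydrogenolysis over palladium cleaves the three aryl benzyl ethers much faster than it attacks the secondary benzylic alcohol or the C2=C3 bond of the flavone under neutral conditions at one atmosphere, so stopping at full debenzylation should give the target.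

**Compound list**

1 | 4-bromo-2,6-dimethoxyphenol | COc1cc(Br)cc(OC)c1O | starting material
2 | ethyl bromoacetate | CCOC(=O)CBr | starting material
3 | ethyl 2-(4-bromo-2,6-dimethoxyphenoxy)acetate | CCOC(=O)COc1c(OC)cc(Br)cc1OC | intermediate
4 | 2-(4-bromo-2,6-dimethoxyphenoxy)acetic acid | OC(=O)COc1c(OC)cc(Br)cc1OC | intermediate
5 | (R)-4-benzyl-2-oxazolidinone | O=C1N[C@H](Cc2ccccc2)CO1 | starting material
6 | 2-(4-bromo-2,6-dimethoxyphenoxy)acetic pivalic anhydride (formed in the flask) | CC(C)(C)C(=O)OC(=O)COc1c(OC)cc(Br)cc1OC | intermediate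
7 | (R)-4-benzyl-3-[2-(4-bromo-2,6-dimethoxyphenoxy)acetyl]oxazolidin-2-one | O=C1OC[C@@H](Cc2ccccc2)N1C(=O)COc1c(OC)cc(Br)cc1OC | intermediate
8 | 4-benzyloxybenzaldehyde | O=Cc1ccc(OCc2ccccc2)cc1 | starting material
9 | Z-dibutylboron enolate of 7 (formed in the flask) | CCCCB(CCCC)O/C(=C\Oc1c(OC)cc(Br)cc1OC)N1C(=O)OC[C@H]1Cc1ccccc1 | intermediate
10 | (R)-4-benzyl-3-[(2R,3S)-3-(4-benzyloxyphenyl)-2-(4-bromo-2,6-dimethoxyphenoxy)-3-hydroxypropanoyl]oxazolidin-2-one | O=C1OC[C@@H](Cc2ccccc2)N1C(=O)[C@H](Oc1c(OC)cc(Br)cc1OC)[C@@H](O)c1ccc(OCc2ccccc2)cc1 | intermediate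
11 | (1S,2S)-1-(4-benzyloxyphenyl)-2-(4-bromo-2,6-dimethoxyphenoxy)propane-1,3-diol | COc1cc(Br)cc(OC)c1O[C@@H](CO)[C@@H](O)c1ccc(OCc2ccccc2)cc1 | intermediate
12 | (4S,5S)-4-(4-benzyloxyphenyl)-5-(4-bromo-2,6-dimethoxyphenoxy)-2,2-dimethyl-1,3-dioxane | COc1cc(Br)cc(OC)c1O[C@@H](COC2(C)C)[C@@H](O2)c2ccc(OCc3ccccc3)cc2 | intermediate
13 | N-methoxy-N-methylacetamide | CC(=O)N(C)OC | starting material
14 | aryllithium from 12, lithium in place of bromine (formed in the flask) | COc1cc([Li])cc(OC)c1O[C@@H](COC2(C)C)[C@@H](O2)c2ccc(OCc3ccccc3)cc2 | intermediate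
15 | 1-[4-{[(4S,5S)-4-(4-benzyloxyphenyl)-2,2-dimethyl-1,3-dioxan-5-yl]oxy}-3,5-dimethoxyphenyl]ethanone | CC(=O)c1cc(OC)c(O[C@@H](COC2(C)C)[C@@H](O2)c2ccc(OCc3ccccc3)cc2)c(OC)c1 | intermediate
16 | 2,4,6-trifluorobenzoyl chloride | O=C(Cl)c1c(F)cc(F)cc1F | starting material
17 | lithium enolate of 15 (formed in the flask) | [Li]OC(=C)c1cc(OC)c(O[C@@H](COC2(C)C)[C@@H](O2)c2ccc(OCc3ccccc3)cc2)c(OC)c1 | intermediate
18 | 1-[4-{[(4S,5S)-4-(4-benzyloxyphenyl)-2,2-dimethyl-1,3-dioxan-5-yl]oxy}-3,5-dimethoxyphenyl]-3-(2,4,6-trifluorophenyl)propane-1,3-dione | O=C(CC(=O)c1cc(OC)c(O[C@@H](COC2(C)C)[C@@H](O2)c2ccc(OCc3ccccc3)cc2)c(OC)c1)c1c(F)cc(F)cc1F | intermediate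
19 | potassium Z-enolate of 18, charge on the oxygen of the ring B side (formed in the flask) | [K+].[O-]/C(=C\C(=O)c1c(F)cc(F)cc1F)c1cc(OC)c(O[C@@H](COC2(C)C)[C@@H](O2)c2ccc(OCc3ccccc3)cc2)c(OC)c1 | intermediate
20 | 2-[4-{[(4S,5S)-4-(4-benzyloxyphenyl)-2,2-dimethyl-1,3-dioxan-5-yl]oxy}-3,5-dimethoxyphenyl]-5,7-difluoro-4H-chromen-4-one | COc1cc(-c2cc(=O)c3c(F)cc(F)cc3o2)cc(OC)c1O[C@@H](COC1(C)C)[C@@H](O1)c1ccc(OCc2ccccc2)cc1 | intermediate
21 | 7-benzyloxy-2-[4-{[(4S,5S)-4-(4-benzyloxyphenyl)-2,2-dimethyl-1,3-dioxan-5-yl]oxy}-3,5-dimethoxyphenyl]-5-fluoro-4H-chromen-4-one (formed in the flask) | COc1cc(-c2cc(=O)c3c(F)cc(OCc4ccccc4)cc3o2)cc(OC)c1O[C@@H](COC1(C)C)[C@@H](O1)c1ccc(OCc2ccccc2)cc1 | intermediate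
22 | 5,7-bis(benzyloxy)-2-[4-{[(4S,5S)-4-(4-benzyloxyphenyl)-2,2-dimethyl-1,3-dioxan-5-yl]oxy}-3,5-dimethoxyphenyl]-4H-chromen-4-one | COc1cc(-c2cc(=O)c3c(OCc4ccccc4)cc(OCc4ccccc4)cc3o2)cc(OC)c1O[C@@H](COC1(C)C)[C@@H](O1)c1ccc(OCc2ccccc2)cc1 | intermediate
23 | 5,7-bis(benzyloxy)-2-[4-{[(1S,2S)-1-(4-benzyloxyphenyl)-1,3-dihydroxypropan-2-yl]oxy}-3,5-dimethoxyphenyl]-4H-chromen-4-one | COc1cc(-c2cc(=O)c3c(OCc4ccccc4)cc(OCc4ccccc4)cc3o2)cc(OC)c1O[C@@H](CO)[C@@H](O)c1ccc(OCc2ccccc2)cc1 | intermediate
24 | (7''S,8''S)-4'',5,7-trihydroxy-3',5'-dimethoxy-4',8''-oxyflavonolignan-7'',9''-diol, that is 2-[4-{[(1S,2S)-1,3-dihydroxy-1-(4-hydroxyphenyl)propan-2-yl]oxy}-3,5-dimethoxyphenyl]-5,7-dihydroxy-4H-chromen-4-one | COc1cc(-c2cc(=O)c3c(O)cc(O)cc3o2)cc(OC)c1O[C@@H](CO)[C@@H](O)c1ccc(O)cc1 | target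

**Step count**

Total step count: 12.
Longest linear sequence: 12 steps, from 1 to 24; the other building blocks (2, 5, 8, 13 and 16) are bought and enter directly.

**Steps most likely to fail**

1. Step 10. The second fluoride, deactivated once the first benzyloxy group is in place, may exchange sluggishly, and long exposure to alkoxide may lead to conjugate addition at C2 followed by opening of ring C. Fallback: the two oxygens are put on ring A before ring C exists, so that the flavone never meets an alkoxide. Setting out from 16, excess sodium benzyloxide (BnOH, NaH, THF/DMSO) should give, by esterification and SNAr at the para and one ortho position, benzyl 2,4-bis(benzyloxy)-6-fluorobenzoate F1. Saponification (NaOH, aqueous dioxane, heat) gives 2,4-bis(benzyloxy)-6-fluorobenzoic acid F2, and oxalyl chloride with catalytic DMF gives 2,4-bis(benzyloxy)-6-fluorobenzoyl chloride F3. Acylation of the lithium enolate 17, made from 15 as in step 8, with F3 gives 1-[2,4-bis(benzyloxy)-6-fluorophenyl]-3-[4-{[(4S,5S)-4-(4-benzyloxyphenyl)-2,2-dimethyl-1,3-dioxan-5-yl]oxy}-3,5-dimethoxyphenyl]propane-1,3-dione F4. Its single ortho fluoride is displaced by the enolate oxygen (K2CO3, DMF, 80 °C) in the same kind of ring closure as step 9. The fallback sets out from 15 and 16 and comes back to the route at 22.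

2. Step 8. The enolate may be acylated on oxygen or twice, and base or enolate may attack the fluorinated ring. Fallback: the C3–C4 bond is made by aldol addition and the oxidation level is adjusted afterwards. Setting out from 15, the lithium enolate 17 is added at −78 °C to commercial 2,4,6-trifluorobenzaldehyde to give 1-[4-{[(4S,5S)-4-(4-benzyloxyphenyl)-2,2-dimethyl-1,3-dioxan-5-yl]oxy}-3,5-dimethoxyphenyl]-3-hydroxy-3-(2,4,6-trifluorophenyl)propan-1-one F5, as a mixture of epimers at the carbinol carbon, which is of no consequence. Oxidation with Dess–Martin periodinane (NaHCO3, CH2Cl2) gives the diketone. The fallback comes back to the route at 18.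

3. Step 12. Over-reduction may occur: hydrogenolysis of the C7''–O bond once the para phenol is free, or saturation of C2=C3. Fallback: the last two steps are run in the opposite order, so that the benzylic oxygen is still held in the dioxane during hydrogenolysis. Setting out from 22, H2 over Pd/C gives 2-[4-{[(4S,5S)-4-(4-hydroxyphenyl)-2,2-dimethyl-1,3-dioxan-5-yl]oxy}-3,5-dimethoxyphenyl]-5,7-dihydroxy-4H-chromen-4-one F6. Brief treatment with aqueous acetic acid at room temperature then releases the diol; the exposure is kept short to limit acid-promoted loss of configuration at C7'' of the free phenol. The fallback comes back to the route at 24.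

**Further compounds**

F1 | step 10 | benzyl 2,4-bis(benzyloxy)-6-fluorobenzoate | O=C(OCc1ccccc1)c1c(F)cc(OCc2ccccc2)cc1OCc1ccccc1
F2 | step 10 | 2,4-bis(benzyloxy)-6-fluorobenzoic acid | OC(=O)c1c(F)cc(OCc2ccccc2)cc1OCc1ccccc1
F3 | step 10 | 2,4-bis(benzyloxy)-6-fluorobenzoyl chloride | O=C(Cl)c1c(F)cc(OCc2ccccc2)cc1OCc1ccccc1
F4 | step 10 | 1-[2,4-bis(benzyloxy)-6-fluorophenyl]-3-[4-{[(4S,5S)-4-(4-benzyloxyphenyl)-2,2-dimethyl-1,3-dioxan-5-yl]oxy}-3,5-dimethoxyphenyl]propane-1,3-dione | O=C(CC(=O)c1cc(OC)c(O[C@@H](COC2(C)C)[C@@H](O2)c2ccc(OCc3ccccc3)cc2)c(OC)c1)c1c(F)cc(OCc2ccccc2)cc1OCc1ccccc1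
F5 | step 8 | 1-[4-{[(4S,5S)-4-(4-benzyloxyphenyl)-2,2-dimethyl-1,3-dioxan-5-yl]oxy}-3,5-dimethoxyphenyl]-3-hydroxy-3-(2,4,6-trifluorophenyl)propan-1-one (both epimers at the carbinol carbon) | OC(CC(=O)c1cc(OC)c(O[C@@H](COC2(C)C)[C@@H](O2)c2ccc(OCc3ccccc3)cc2)c(OC)c1)c1c(F)cc(F)cc1F
F6 | step 12 | 2-[4-{[(4S,5S)-4-(4-hydroxyphenyl)-2,2-dimethyl-1,3-dioxan-5-yl]oxy}-3,5-dimethoxyphenyl]-5,7-dihydroxy-4H-chromen-4-one | COc1cc(-c2cc(=O)c3c(O)cc(O)cc3o2)cc(OC)c1O[C@@H](COC1(C)C)[C@@H](O1)c1ccc(O)cc1
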